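The route rests on treating the C1–C2 bond of the benzene ring as an aryne: C1 carries the propanoate chain, C2 a hydroxyl, and the neighbouring C3 methoxy oxygen polarises the triple bond. In one flask a masked propanal β-anion (acetal Grignard reagent) adds to C1 and the magnesium left on C2 is turned into the phenol through a borate, so that the aryl–chain C–C bond and the C2–O bond are made together. The aryne precursor is the benzyl ether of 4-fluoro-2-methoxyphenol, lithiated between F and OMe. Acetal hydrolysis, lactol oxidation, alkoxide opening of the dihydrocoumarin with octadecanol and hydrogenolysis complete the synthesis.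

Key step: step 3

Remark: the target has no stereocentre; the one stereocentre met on the way, the hemiacetal carbon of the lactol, forms as a racemate and is removed by the following oxidation.

Step 1
Reactants: 1 4-fluoro-2-methoxyphenol
Product: 2 1-(benzyloxy)-4-fluoro-2-methoxybenzene
Conditions: BnBr (1.1 equiv), K2CO3 (1.5 equiv), DMF, rt
Reagents that add atoms: benzyl bromide, BrCc1ccccc1
Why: Williamson ether synthesis, in which the phenoxide formed with K2CO3 displaces bromide from the benzylic carbon by SN2 and nothing else in 1 reacts under these conditions.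

Step 2
Reactants: 3 2-(2-bromoethyl)-1,3-dioxane
Product: 4 [2-(1,3-dioxan-2-yl)ethyl]magnesium bromide
Conditions: Mg turnings (1.5 equiv), I2 (cat.), THF, 25–35 °C; titrate before use
Reagents that add atoms: magnesium, [Mg]
Why: Grignard formation by insertion of magnesium into the primary C–Br bond; the six-membered acetal does not fragment or cyclise at room temperature in THF, so this homoenolate equivalent can be kept in solution.

Step 3
Reactants: 2 1-(benzyloxy)-4-fluoro-2-methoxybenzene, 4 [2-(1,3-dioxan-2-yl)ethyl]magnesium bromide
Product: 9 3-(benzyloxy)-6-[2-(1,3-dioxan-2-yl)ethyl]-2-methoxyphenol, via aryllithium 5 (not isolated), via aryne 6 (not isolated), via arylmagnesium bromide 7 (not isolated), via dimethyl arylboronate 8 (not isolated)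
Conditions: n-BuLi (1.05 equiv), THF, −78 °C, 1 h; 4 (2.5 equiv), −78 °C → rt; B(OMe)3 (5 equiv), −78 °C → rt; 30% aq. H2O2, AcOH, 0 °C → rt
Reagents that add atoms: hydrogen peroxide, OO (phenolic oxygen of 9); n-butyllithium, [Li]CCCC (lithium of 5 only); trimethyl borate, COB(OC)OC (boron and methoxy groups of 8 only)
Why: n-BuLi removes the ring hydrogen of 2 that lies between fluorine and the methoxy group, the most acidic site because two σ-withdrawing heteroatoms flank it, and on warming aryllithium 5 loses LiF (E1cB-type β-elimination) to give aryne 6. Grignard reagent 4 then adds across the strained triple bond (aryne carbomagnesiation): its carbon bonds to the aryne carbon remote from the methoxy group and magnesium ends on the carbon next to it, because the negative charge that builds up in the plane of the ring is best placed beside the inductively withdrawing, magnesium-coordinating oxygen. Arylmagnesium 7 is trapped by B(OMe)3 as boronate 8, and hydroperoxide addition to boron followed by 1,2-shift of the aryl group from boron to oxygen and hydrolysis releases phenol 9. The closest known reaction types are the three-component coupling of 3-alkoxybenzynes with Grignard reagents and electrophiles and the borylation–oxidation of arylmagnesium halides to phenols. No ring is closed and no stereocentre is formed. The step needs regioselective addition (chain to C1, metal to C2 of the target ring), which the C3 methoxy group next to the aryne secures, and chemoselectivity at the aryne, which the excess of 4 and the use of only one equivalent of n-BuLi at −78 °C (no butyl addition, no benzylic metalation of the benzyl ether) secure.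

Step 4
Reactants: 9 3-(benzyloxy)-6-[2-(1,3-dioxan-2-yl)ethyl]-2-methoxyphenol
Product: 11 7-(benzyloxy)-8-methoxy-3,4-dihydro-2H-chromen-2-ol, via hydroxy aldehyde 10 (not isolated)
Conditions: 1 M aq. HCl/THF (1:3), 0.05 M, 50 °C
Reagents that add atoms: water, O
Why: Acid-catalysed acetal hydrolysis frees aldehyde 10, which the neighbouring phenol oxygen captures as the six-membered cyclic hemiacetal (ring–chain tautomerism favours the 2-chromanol); the hemiacetal carbon forms as an equilibrating racemate that step 5 removes, and the benzyl and methyl ethers are stable to dilute aqueous acid.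

Step 5
Reactants: 11 7-(benzyloxy)-8-methoxy-3,4-dihydro-2H-chromen-2-ol
Product: 12 7-(benzyloxy)-8-methoxy-3,4-dihydro-2H-chromen-2-one
Conditions: n-Pr4N[RuO4] (5 mol %), N-methylmorpholine N-oxide (1.5 equiv), 4 Å MS, CH2Cl2, rt
Reagents that add atoms: none
Why: Ley–Griffith oxidation of a lactol to the lactone with catalytic perruthenate and an amine oxide as terminal oxidant, under neutral anhydrous conditions that leave the benzyl ether and the electron-rich ring untouched; the hemiacetal stereocentre becomes the sp2 lactone carbon.

Step 6
Reactants: 12 7-(benzyloxy)-8-methoxy-3,4-dihydro-2H-chromen-2-one, 13 octadecan-1-ol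
Product: 14 octadecyl 3-[4-(benzyloxy)-2-hydroxy-3-methoxyphenyl]propanoate
Conditions: 13 (1.2 equiv), NaH (1.2 equiv), THF, 0 °C → rt; then 12, 0 °C → rt; AcOH (1.3 equiv), 0 °C
Reagents that add atoms: none
Why: Transesterification by nucleophilic acyl substitution, in which the primary alkoxide opens the aryl ester and releases a phenoxide far less basic than the alkoxide consumed, so the ring opening is driven forward with little excess alcohol, and a cold weak-acid quench returns the phenol without acid-catalysed relactonisation.

Step 7
Reactants: 14 octadecyl 3-[4-(benzyloxy)-2-hydroxy-3-methoxyphenyl]propanoate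
Product: 15 octadecyl 3-(2,4-dihydroxy-3-methoxyphenyl)propanoate
Conditions: H2 (1 atm), Pd/C (10 wt %, cat.), EtOAc, rt
Reagents that add atoms: none
Why: Catalytic hydrogenolysis of the benzyl aryl ether on palladium under neutral conditions in a non-nucleophilic solvent, which should leave the alkyl ester, the methyl ether and the free ortho-phenol untouched and avoid transesterification or lactonisation.

Compound list
1 | 4-fluoro-2-methoxyphenol | COc1cc(F)ccc1O | starting material
2 | 1-(benzyloxy)-4-fluoro-2-methoxybenzene | COc1cc(F)ccc1OCc1ccccc1 | intermediate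
3 | 2-(2-bromoethyl)-1,3-dioxane | BrCCC1OCCCO1 | starting material
4 | [2-(1,3-dioxan-2-yl)ethyl]magnesium bromide | Br[Mg]CCC1OCCCO1 | intermediate
5 | [3-(benzyloxy)-6-fluoro-2-methoxyphenyl]lithium (aryllithium, not isolated) | [Li]c1c(F)ccc(OCc2ccccc2)c1OC | intermediate
6 | 1-(benzyloxy)-3,4-didehydro-2-methoxybenzene (4-benzyloxy-3-methoxybenzyne, not isolated) | COC1=C(OCc2ccccc2)C=CC#C1 | intermediate
7 | {3-(benzyloxy)-6-[2-(1,3-dioxan-2-yl)ethyl]-2-methoxyphenyl}magnesium bromide (not isolated) | COc1c([Mg]Br)c(CCC2OCCCO2)ccc1OCc1ccccc1 | intermediate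
8 | dimethyl {3-(benzyloxy)-6-[2-(1,3-dioxan-2-yl)ethyl]-2-methoxyphenyl}boronate (not isolated) | COB(OC)c1c(CCC2OCCCO2)ccc(OCc2ccccc2)c1OC | intermediate
9 | 3-(benzyloxy)-6-[2-(1,3-dioxan-2-yl)ethyl]-2-methoxyphenol | COc1c(O)c(CCC2OCCCO2)ccc1OCc1ccccc1 | intermediate
10 | 3-[4-(benzyloxy)-2-hydroxy-3-methoxyphenyl]propanal (not isolated) | COc1c(O)c(CCC=O)ccc1OCc1ccccc1 | intermediate
11 | 7-(benzyloxy)-8-methoxy-3,4-dihydro-2H-chromen-2-ol (racemic, configurationally labile hemiacetal at C2) | COc1c(OCc2ccccc2)ccc2c1OC(O)CC2 | intermediate
12 | 7-(benzyloxy)-8-methoxy-3,4-dihydro-2H-chromen-2-one | COc1c(OCc2ccccc2)ccc2c1OC(=O)CC2 | intermediate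
13 | octadecan-1-ol | CCCCCCCCCCCCCCCCCCO | starting material
14 | octadecyl 3-[4-(benzyloxy)-2-hydroxy-3-methoxyphenyl]propanoate | CCCCCCCCCCCCCCCCCCOC(=O)CCc1ccc(OCc2ccccc2)c(OC)c1O | intermediate
15 | octadecyl 3-(2,4-dihydroxy-3-methoxyphenyl)propanoate | CCCCCCCCCCCCCCCCCCOC(=O)CCc1ccc(O)c(OC)c1O | target

Total step count: 7
Longest linear sequence: 6 steps (steps 1, 3, 4, 5, 6, 7 from compound 1; equally steps 2–7 from compound 3)

Steps most likely to fail

1. Step 3.
Risk: the aryne may be captured by aryllithium 5 or may oligomerise faster than the chelated primary alkyl Grignard reagent adds. The doubly ortho-substituted arylmagnesium 7 may also be borylated incompletely and then protonated on work-up.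
Fallback (no aryne): it sets out from octadecan-1-ol 13 and comes back to the route at target 15. Compound 13 would be acylated with acryloyl chloride and Et3N in CH2Cl2 at 0 °C to give octadecyl prop-2-enoate F1. Separately, commercial 2-methoxybenzene-1,3-diol would be benzylated twice (BnBr, K2CO3, DMF) to 1,3-bis(benzyloxy)-2-methoxybenzene F2. Its two equivalent positions para to a benzyloxy group make bromination with NBS in MeCN at 0 °C regiochemically unambiguous, which should give 1,3-bis(benzyloxy)-4-bromo-2-methoxybenzene F3. Heck coupling of F3 with F1 (Pd(OAc)2, P(o-tol)3, Et3N, DMF, 100 °C) should give octadecyl (2E)-3-[2,4-bis(benzyloxy)-3-methoxyphenyl]prop-2-enoate F4. Hydrogenation over Pd/C in EtOAc would saturate the alkene and remove both benzyl groups to give 15.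

2. Step 4.
Risk: under aqueous acid the cyclic oxocarbenium ion related to lactol 11 may lose a proton to give a 4H-chromene or alkylate the electron-rich ring of a second molecule, so that oligomers form. Cleavage of the 1,3-dioxane may also be sluggish.
Fallback (open chain, no lactol or lactone): it sets out from 9 and comes back at 15. Benzylation of the phenol of 9 (BnBr, K2CO3, DMF) should give 2-{2-[2,4-bis(benzyloxy)-3-methoxyphenyl]ethyl}-1,3-dioxane F5. With no free ortho-hydroxyl, hydrolysis (2 M aq. HCl, THF, 50 °C) stops at the acyclic aldehyde 3-[2,4-bis(benzyloxy)-3-methoxyphenyl]propanal F6. Pinnick oxidation (NaClO2, NaH2PO4, 2-methylbut-2-ene, t-BuOH/H2O) would give 3-[2,4-bis(benzyloxy)-3-methoxyphenyl]propanoic acid F7. Steglich esterification with 13 (EDC·HCl, DMAP, CH2Cl2) would give octadecyl 3-[2,4-bis(benzyloxy)-3-methoxyphenyl]propanoate F8. Hydrogenolysis (H2, Pd/C, EtOAc) then removes both benzyl groups to give 15.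

3. Step 6.
Risk: the ring opening is reversible, so conversion may stay incomplete, or the product may relactonise with loss of octadecanol during quench and purification.
Fallback (ester bond made at the alkyl carbon instead of the acyl carbon): it sets out from lactone 12 and comes back at 14. Saponification (LiOH, THF/H2O, 0 °C, then cold acidification to pH 4–5) should give 3-[4-(benzyloxy)-2-hydroxy-3-methoxyphenyl]propanoic acid F9. Used crude, F9 would be alkylated at the carboxylate only with commercial 1-bromooctadecane (KHCO3, DMF, 40 °C) to give 14, since hydrogen carbonate is too weak a base to ionise the phenol.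

Further compounds
F1 | step 3 | octadecyl prop-2-enoate | C=CC(=O)OCCCCCCCCCCCCCCCCCC
F2 | step 3 | 1,3-bis(benzyloxy)-2-methoxybenzene | COc1c(OCc2ccccc2)cccc1OCc1ccccc1
F3 | step 3 | 1,3-bis(benzyloxy)-4-bromo-2-methoxybenzene | COc1c(OCc2ccccc2)ccc(Br)c1OCc1ccccc1
F4 | step 3 | octadecyl (2E)-3-[2,4-bis(benzyloxy)-3-methoxyphenyl]prop-2-enoate | CCCCCCCCCCCCCCCCCCOC(=O)/C=C/c1ccc(OCc2ccccc2)c(OC)c1OCc1ccccc1
F5 | step 4 | 2-{2-[2,4-bis(benzyloxy)-3-methoxyphenyl]ethyl}-1,3-dioxane | COc1c(OCc2ccccc2)ccc(CCC2OCCCO2)c1OCc1ccccc1
F6 | step 4 | 3-[2,4-bis(benzyloxy)-3-methoxyphenyl]propanal | COc1c(OCc2ccccc2)ccc(CCC=O)c1OCc1ccccc1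
F7 | step 4 | 3-[2,4-bis(benzyloxy)-3-methoxyphenyl]propanoic acid | COc1c(OCc2ccccc2)ccc(CCC(=O)O)c1OCc1ccccc1
F8 | step 4 | octadecyl 3-[2,4-bis(benzyloxy)-3-methoxyphenyl]propanoate | CCCCCCCCCCCCCCCCCCOC(=O)CCc1ccc(OCc2ccccc2)c(OC)c1OCc1ccccc1
F9 | step 6 | 3-[4-(benzyloxy)-2-hydroxy-3-methoxyphenyl]propanoic acid | COc1c(O)c(CCC(=O)O)ccc1OCc1ccccc1
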